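## Retrosynthetic overview

1. The acid comes from its methyl ester. The E,E-diene is cut at its central C–C bond by Suzuki–Miyaura coupling into an (E)-alkenyl boronate on the dioxolane core and (1E,4Z)-1-iodohepta-1,4-diene, which is made from (Z)-hex-3-enal.
2. The boronate comes from a terminal alkene by cross-metathesis. The C3–CH2CO2Me bond comes from catalyst-controlled addition of a silyl ketene acetal to the peroxycarbenium ion of a 1,2-dioxolan-3-ol; this sets C3.
3. The dioxolan-3-ol comes from ring enlargement of a 2,2,4-trisubstituted oxetane. H2O2 opens the tertiary C–O bond from the back side (sets C5 by inversion), then the alcohol is oxidised and the ring closes.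
4. The oxetane comes from one-carbon ring enlargement of a 2,2-disubstituted oxirane by ethylidene transfer. The oxirane comes from enantioselective methylene transfer to dec-9-en-2-one, made from 6-bromohex-1-ene and but-3-en-2-one.
5. Ring order: oxirane, then oxetane, then the 1,2-dioxolane (the only ring of the target). The triene is attached last.

Assumption: the sense of induction of the chiral catalyst in step 2 is as drawn; if a pilot run shows the opposite sense, the mirror-image catalyst is used. In step 5 whichever catalyst enantiomer delivers the drawn product in a pilot run is taken.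

## Route

Step 1
Reactants: 1 6-bromohex-1-ene; 2 but-3-en-2-one
Product: 5 dec-9-en-2-one, via hex-5-en-1-ylmagnesium bromide 3 (not isolated), via silyl enol ether 4 (not isolated)
Conditions: Mg, THF, rt; then CuBr·SMe2 (10 mol %), Me3SiCl (2 equiv), 2, THF, −78 °C; 1 M HCl work-up
Reagents that add atoms: none
Why: Copper-catalysed, Me3SiCl-accelerated conjugate (1,4-) addition of a primary Grignard reagent to an enone gives the silyl enol ether, which the acidic work-up turns into the methyl ketone; no stereocentre is formed.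

Step 2
Reactants: 5 dec-9-en-2-one
Product: 7 (2R,4RS)-2,4-dimethyl-2-(oct-7-en-1-yl)oxetane, via (R)-oxirane 6 (not isolated)
Conditions: Me3S(O)Cl/NaH (1.05 equiv ylide), LaLi3[(R)-binaphthoxide]3 (5 mol %), [2,4,6-(MeO)3C6H2]3P=O (5 mol %), MS 5 Å, THF, rt; then [PhS(O)(NMe2)Et]BF4/NaH (2 equiv ylide), THF/DMSO, 55 °C
Reagents that add atoms: trimethylsulfoxonium chloride, C[S+](C)(C)=O.[Cl-]; (dimethylamino)ethylphenyloxosulfonium tetrafluoroborate, CC[S+](=O)(N(C)C)c1ccccc1.F[B-](F)(F)F
Why: Proposed new method: stage one is the known LaLi3(binaphthoxide)3-catalysed enantioselective Corey–Chaykovsky methylene transfer to an alkyl methyl ketone, which sets the quaternary C–O centre as R (usually above 90% ee); the new part is the ring enlargement of the oxirane with an aminosulfoxonium ethylide, in which the ylide carbon opens the oxirane at its CH2 and the tertiary alkoxide then displaces neutral N,N-dimethylbenzenesulfinamide in a 4-exo-tet closure, so the C–O bond at the stereocentre is never broken (retention) and the new C4 centre (about 1:1) is erased in step 4; the closest known reaction is the oxirane-to-oxetane ring expansion with dimethylsulfoxonium methylide, shown so far only for CH2 transfer.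

Step 3
Reactants: 7 (2R,4RS)-2,4-dimethyl-2-(oct-7-en-1-yl)oxetane
Product: 8 (4S)-4-hydroperoxy-4-methyldodec-11-en-2-ol
Conditions: anhydrous H2O2 (ca. 3 M in Et2O, 10 equiv), Me3SiOTf (0.2 equiv), Et2O, −78 to −20 °C
Reagents that add atoms: hydrogen peroxide, OO
Why: Lewis-acid-catalysed perhydrolysis of an oxetane: H2O2 attacks the activated ring at the tertiary carbon in an SN2-like, strain-releasing back-side opening, so this centre is inverted from R to S and the O–O unit is installed.

Step 4
Reactants: 8 (4S)-4-hydroperoxy-4-methyldodec-11-en-2-ol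
Product: 10 (5S)-3,5-dimethyl-5-(oct-7-en-1-yl)-1,2-dioxolan-3-ol, via hydroperoxy ketone 9 (not isolated)
Conditions: 4-acetamido-2,2,6,6-tetramethyl-1-oxopiperidinium tetrafluoroborate (1.1 equiv), silica gel, CH2Cl2, rt
Reagents that add atoms: none
Why: Oxoammonium oxidation is a hydride transfer from the carbinol C–H; the tertiary hydroperoxide has no such hydrogen and its one-electron oxidation is uphill, and the β-hydroperoxy ketone closes at once to the five-membered peroxyhemiketal, completing the oxetane-to-1,2-dioxolane ring enlargement (C3 is an anomeric mixture, C5 is untouched).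

Step 5
Reactants: 10 (5S)-3,5-dimethyl-5-(oct-7-en-1-yl)-1,2-dioxolan-3-ol; 11 tert-butyl[(1-methoxyethenyl)oxy]dimethylsilane
Product: 14 methyl 2-[(3R,5S)-3,5-dimethyl-5-(oct-7-en-1-yl)-1,2-dioxolan-3-yl]acetate, via O-silyl peroxyketal 12 (not isolated), via peroxycarbenium ion 13 (not isolated)
Conditions: confined imidodiphosphorimidate Brønsted acid (IDPi, from two 3,3'-diaryl-BINOL units, N-triflyl groups; 2 mol %; the enantiomer that gives the 3R ester), 11 (2.5 equiv), Et2O, −78 to −60 °C; aq NaHCO3
Reagents that add atoms: none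
Why: Proposed new method: the first equivalent of 11 silylates the hemiketal (12) and converts the IDPi acid into its silylium form, which removes the silyloxy group as the disiloxane and leaves the planar peroxycarbenium ion 13 paired with the confined chiral anion; this anion shields one face, so the second equivalent of 11 attacks C3 from the open face and gives the 3R quaternary centre (the remote C5 centre, Me versus CH2R, gives almost no bias, so control must come from the catalyst), C5 is untouched, and the few percent of 5R material carried from steps 2 and 3 becomes a separable diastereomer, which raises the ee of 14; the closest known reactions are the TiCl4- or Me3SiOTf-promoted, unselective substitution of 3-alkoxy-1,2-dioxolanes by silyl ketene acetals and the IDPi/silylium-catalysed enantioselective Mukaiyama additions to cyclic oxocarbenium ions and to simple methyl ketones.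

Step 6
Reactants: 14 methyl 2-[(3R,5S)-3,5-dimethyl-5-(oct-7-en-1-yl)-1,2-dioxolan-3-yl]acetate; 15 2-ethenyl-4,4,5,5-tetramethyl-1,3,2-dioxaborolane
Product: 16 methyl 2-[(3R,5S)-3,5-dimethyl-5-[(7E)-8-(4,4,5,5-tetramethyl-1,3,2-dioxaborolan-2-yl)oct-7-en-1-yl]-1,2-dioxolan-3-yl]acetate
Conditions: 15 (3 equiv), second-generation Hoveyda–Grubbs catalyst RuCl2(H2IMes)(=CH-C6H4-2-OiPr) (5 mol %), CH2Cl2, 40 °C
Reagents that add atoms: none
Why: Olefin cross-metathesis of a terminal alkene with a vinyl boronate is E-selective for steric reasons and is driven by loss of ethene; a fully substituted dialkyl peroxide tolerates ruthenium alkylidenes.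

Step 7
Reactants: 17 (Z)-hex-3-enal
Product: 18 (1E,4Z)-1-iodohepta-1,4-diene
Conditions: CrCl2 (6 equiv), CHI3 (2 equiv), THF/1,4-dioxane, 0 °C
Reagents that add atoms: iodoform, IC(I)I
Why: Takai olefination: the geminal dichromium species formed from CHI3 and divalent chromium adds to the aldehyde and eliminates to the E-iodoalkene; the medium is not basic, so the Z β,γ-alkene neither moves into conjugation nor isomerises.

Step 8
Reactants: 16 alkenyl boronate of step 6; 18 (1E,4Z)-1-iodohepta-1,4-diene
Product: 19 methyl 2-[(3R,5S)-3,5-dimethyl-5-[(7E,9E,12Z)-pentadeca-7,9,12-trien-1-yl]-1,2-dioxolan-3-yl]acetate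
Conditions: PdCl2(dppf) (5 mol %), K3PO4 (3 equiv), THF/H2O 10:1, degassed, rt
Reagents that add atoms: none
Why: Suzuki–Miyaura coupling of an alkenyl boronate with an alkenyl iodide keeps both alkene geometries, giving the E,E-diene next to the untouched Z-alkene; the hindered peroxide survives zerovalent palladium at room temperature with a chelating phosphine.

Step 9
Reactants: 19 methyl ester of step 8
Product: 20 2-[(3R,5S)-3,5-dimethyl-5-[(7E,9E,12Z)-pentadeca-7,9,12-trien-1-yl]-1,2-dioxolan-3-yl]acetic acid
Conditions: LiOH (3 equiv), THF/H2O, 0 °C; then 1 M HCl to pH 4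
Reagents that add atoms: lithium hydroxide, [Li+].[OH-]
Why: Mild saponification (acyl–oxygen cleavage) frees the acid; at 0 °C hydroxide attacks the ester carbonyl faster than it enolises the ester, so no retro-oxa-Michael opening of the peroxide occurs and neither stereocentre is touched.

## Compound list

1 | 6-bromohex-1-ene | C=CCCCCBr | starting material
2 | but-3-en-2-one | CC(=O)C=C | starting material
3 | hex-5-en-1-ylmagnesium bromide | C=CCCCC[Mg]Br | intermediate
4 | (deca-2,9-dien-2-yloxy)trimethylsilane (E/Z mixture) | C=CCCCCCC=C(C)O[Si](C)(C)C | intermediate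
5 | dec-9-en-2-one | CC(=O)CCCCCCC=C | intermediate
6 | (2R)-2-methyl-2-(oct-7-en-1-yl)oxirane | C=CCCCCCC[C@]1(C)CO1 | intermediate
7 | (2R,4RS)-2,4-dimethyl-2-(oct-7-en-1-yl)oxetane | C=CCCCCCC[C@]1(C)CC(C)O1 | intermediate
8 | (4S)-4-hydroperoxy-4-methyldodec-11-en-2-ol (C2 epimers) | C=CCCCCCC[C@](C)(OO)CC(C)O | intermediate
9 | (4S)-4-hydroperoxy-4-methyldodec-11-en-2-one | C=CCCCCCC[C@](C)(OO)CC(C)=O | intermediate
10 | (5S)-3,5-dimethyl-5-(oct-7-en-1-yl)-1,2-dioxolan-3-ol (C3 anomers) | C=CCCCCCC[C@@]1(C)CC(C)(O)OO1 | intermediate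
11 | tert-butyl[(1-methoxyethenyl)oxy]dimethylsilane (O-silyl-protected enol of methyl acetate) | C=C(OC)O[Si](C)(C)C(C)(C)C | starting material
12 | (5S)-3-[(tert-butyldimethylsilyl)oxy]-3,5-dimethyl-5-(oct-7-en-1-yl)-1,2-dioxolane | C=CCCCCCC[C@@]1(C)CC(C)(O[Si](C)(C)C(C)(C)C)OO1 | intermediate
13 | (5S)-3,5-dimethyl-5-(oct-7-en-1-yl)-4,5-dihydro-1,2-dioxol-2-ium (peroxycarbenium ion, IDPi counter-anion) | C=CCCCCCC[C@@]1(C)CC(C)=[O+]O1 | intermediate
14 | methyl 2-[(3R,5S)-3,5-dimethyl-5-(oct-7-en-1-yl)-1,2-dioxolan-3-yl]acetate | C=CCCCCCC[C@@]1(C)C[C@](C)(CC(=O)OC)OO1 | intermediate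
15 | 2-ethenyl-4,4,5,5-tetramethyl-1,3,2-dioxaborolane (pinacol-protected vinylboronic acid) | C=CB1OC(C)(C)C(C)(C)O1 | starting material
16 | methyl 2-[(3R,5S)-3,5-dimethyl-5-[(7E)-8-(4,4,5,5-tetramethyl-1,3,2-dioxaborolan-2-yl)oct-7-en-1-yl]-1,2-dioxolan-3-yl]acetate | CC1(C)OB(/C=C/CCCCCC[C@@]2(C)C[C@](C)(CC(=O)OC)OO2)OC1(C)C | intermediate
17 | (Z)-hex-3-enal | CC/C=C\CC=O | starting material
18 | (1E,4Z)-1-iodohepta-1,4-diene | CC/C=C\C/C=C/I | intermediate
19 | methyl 2-[(3R,5S)-3,5-dimethyl-5-[(7E,9E,12Z)-pentadeca-7,9,12-trien-1-yl]-1,2-dioxolan-3-yl]acetate | CC/C=C\C/C=C/C=C/CCCCCC[C@@]1(C)C[C@](C)(CC(=O)OC)OO1 | intermediate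
20 | 2-[(3R,5S)-3,5-dimethyl-5-[(7E,9E,12Z)-pentadeca-7,9,12-trien-1-yl]-1,2-dioxolan-3-yl]acetic acid | CC/C=C\C/C=C/C=C/CCCCCC[C@@]1(C)C[C@](C)(CC(=O)O)OO1 | target

## Step count and risks

Total step count: 9. Longest linear sequence: 8 (steps 1–6, 8 and 9).

**Step 2 (new ring enlargement).**
- Risk: the γ-oxido sulfoxonium intermediate may lose the sulfinamide by E2 to give a homoallylic alcohol. It may also fragment in the Grob sense back to 5 instead of closing at a secondary carbon.
- Fallback (known chemistry, acyl-anion route plus Williamson closure): set out from 6, isolated after the first stage.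
- Open 6 with 2-lithio-2-methyl-1,3-dithiane (THF/DMPU) to the hydroxy dithiane F1.
- Unmask with MeI/CaCO3 in aqueous MeCN to the β-hydroxy ketone F2, then reduce with NaBH4 to the 1,3-diol F3.
- Mesylate only the secondary hydroxyl (MsCl, pyridine, 0 °C) to the monomesylate F4 and close with KOtBu in THF.
- This comes back to the route at 7 with the same R centre, at the cost of four more steps.

**Step 4 (alcohol oxidation beside a free hydroperoxide).**
- Risk: the oxidation may be slow, or the acid released may degrade the hydroperoxide.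
- Fallback (mask, oxidise, unmask): set out from 8 and cap the OOH group with 2-methoxypropene/PPTS to the peroxyketal alcohol F5.
- Oxidise with Dess–Martin periodinane to the peroxyketal ketone F6.
- Strip the ketal with aqueous AcOH/THF, whereupon the hydroperoxy ketone closes.
- This comes back at 10.

**Step 5 (new catalyst-controlled alkylation).**
- Risk: the ion pair may react slowly, or with low facial selectivity at a fully substituted peroxycarbenium carbon.
- Fallback (known stoichiometric Lewis-acid chemistry plus separation): set out from 10 and form the 3-methoxy-1,2-dioxolane F7 with MeOH/PPTS.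
- Treat F7 with TiCl4 and 11 in CH2Cl2 at −78 °C. This gives 14 together with its C3 epimer F8 (about 1:1), removed by chromatography.
- This comes back at 14.

## Further compounds

F1 | step 2 | (2R)-2-methyl-1-(2-methyl-1,3-dithian-2-yl)dec-9-en-2-ol | C=CCCCCCC[C@@](C)(O)CC1(C)SCCCS1
F2 | step 2 | (4R)-4-hydroxy-4-methyldodec-11-en-2-one | C=CCCCCCC[C@@](C)(O)CC(C)=O
F3 | step 2 | (4R)-4-methyldodec-11-ene-2,4-diol (C2 epimers) | C=CCCCCCC[C@@](C)(O)CC(C)O
F4 | step 2 | (4R)-4-hydroxy-4-methyldodec-11-en-2-yl methanesulfonate | C=CCCCCCC[C@@](C)(O)CC(C)OS(C)(=O)=O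
F5 | step 4 | (4S)-4-[(2-methoxypropan-2-yl)peroxy]-4-methyldodec-11-en-2-ol | C=CCCCCCC[C@](C)(OOC(C)(C)OC)CC(C)O
F6 | step 4 | (4S)-4-[(2-methoxypropan-2-yl)peroxy]-4-methyldodec-11-en-2-one | C=CCCCCCC[C@](C)(OOC(C)(C)OC)CC(C)=O
F7 | step 5 | (5S)-3-methoxy-3,5-dimethyl-5-(oct-7-en-1-yl)-1,2-dioxolane | C=CCCCCCC[C@@]1(C)CC(C)(OC)OO1
F8 | step 5 | methyl 2-[(3S,5S)-3,5-dimethyl-5-(oct-7-en-1-yl)-1,2-dioxolan-3-yl]acetate | C=CCCCCCC[C@@]1(C)C[C@@](C)(CC(=O)OC)OO1
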